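**Compound numbers used throughout**

1 (2E,6E)-farnesol · 2 umbelliferone · 3 umbelliprenin · 4 12-hydroxyumbelliprenin · 5 (10R,11R)-epoxy alcohol · 6 its TBDPS ether (cyclisation precursor) · 7 bicyclic 3,8-diol 15-silyl ether (cyclisation product) · 8 triol · 9 angelic acid · 10 mixed anhydride · 11 target.

Locants: the open-chain compounds 3–6 carry farnesyl locants (C1 = OCH2, C12 = the E-terminal carbon). The bicyclic compounds 7, 8 and 11 carry decalin locants C1–C10 (ring A = C1–C5, C10; ring B = C5–C10), with C11 the CH2 on C9 and C15 the oxygenated CH2 on C4. Chain C11, C10, C6, C7, C2, C3, C1 and C12 become C4, C3, C5, C10, C9, C8, C11 and C15.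

## Analysis of the target

Target 11 is a sesquiterpene coumarin ether: a trans-fused decalin whose C11 is bound through oxygen to C7 of a coumarin and whose C15 oxygen carries a (Z)-2-methylbut-2-enoyl (angeloyl) group. All six stereocentres lie in the decalin: the secondary carbinol C3 (R), quaternary C4 (S), C5 (S), the tertiary carbinol C8 (S), C9 (R) and quaternary C10 (R). In the chair–chair trans-decalin the C10 methyl and H5 are axial and anti. O3, the C15 acyloxymethyl group, the C8 hydroxyl and the C11 aryloxymethyl group are all equatorial, and the methyls on C4 and C8 are axial, syn to the C10 methyl. The angelate isomerises easily to its E isomer, the coumarin lactone is open to hydride and hydroxide and has a Lewis-basic carbonyl, the tertiary C8 hydroxyl can be lost under acid, and O3 and O15 form a 1,3-diol across which acyl groups can migrate. The difficulty lies in two quaternary carbons and a tertiary carbinol packed among six stereocentres, in an aryl ether on the neopentyl-type carbon C11, and in acylating one of three hydroxyls. The strategy rests on one pattern: the C3 carbinol next to quaternary C4 (methyl and C15H2O), the trans C5–C10 fusion with its angular methyl, the tertiary carbinol C8 and the C9–C11H2–O–aryl arm. This is exactly what an all-chair, all-anti cation cascade would leave behind from an all-E 10,11-epoxyfarnesyl aryl ether whose E-terminal methyl is oxygenated.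

## Retrosynthetic reasoning

**11 ⇒ 8 + 9.** The acyl C–O bond at O15 is cut first. The angelate is the most fragile group, so it should be introduced last, from 9 through its activated form 10. The forward step has to acylate the primary hydroxyl of 8 in preference to the hindered secondary O3 and the tertiary O8, and must not isomerise the Z alkene.

**8 ⇒ 7.** The O15–Si bond is cut. O15 needs a mask during the cation cascade that neither participates at the neighbouring cationic carbon nor chelates the Lewis acid, which rules out esters and favours a bulky silyl ether. Fluoride removes it without touching the lactone, the aryl ether or the carbinols.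

**7 ⇒ 6.** C4–C5, C9–C10 and C8–O are cut together; this is the disconnection that carries the plan. These are the bonds a cation started at C4 forms one after the other, so cutting them unfolds both rings into an open chain. Any other cut leaves a quaternary carbon to be built separately. Five stereocentres are exchanged for one epoxide and two alkene geometries. The forward reaction has to open the epoxide at its tertiary carbon, run through a chair–chair fold, and end by taking up a hydroxyl from the medium rather than by losing a proton.

**6 ⇒ 5 ⇒ 4.** The silyl ether is removed and the two epoxide C–O bonds are cut. Because C12 is oxygenated, 4 is an allylic alcohol, so the epoxide can be set by a reagent-controlled, hydroxyl-directed asymmetric epoxidation. The two internal alkenes carry no directing group and are left alone. This one step fixes the absolute configuration of the whole target.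

**4 ⇒ 3.** The C12–O bond is cut, that is, an allylic C–H oxidation of the E-terminal methyl of 3. The terminal alkene is the most electron-rich and least hindered of the three, and selenium-based allylic oxidation gives the E-allylic alcohol by its mechanism.

**3 ⇒ 1 + 2.** The aryl O–C1 bond is cut. The ether is made at the start, when C1 is an unhindered allylic carbon. After cyclisation the same carbon is C11, next to quaternary C10 and the fully substituted C8, where substitution would be poor. The coumarin then rides through the route as a spectator.

## Alternatives that were turned down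

**Alternative 1:** ring B is cut at C7–C8 and C7 is re-attached to C9. This leads back to the ring-contracted acetyl carbinol A2, a hydrindane whose five-membered ring carries hydroxyl and acetyl on C9. In the forward step an alkoxide at C9 drives an α-ketol shift: C7 migrates to the acetyl carbon, C9 becomes a ketone, and the ring expands to the 8-hydroxy-8-methyl decalin-9-one acetonide A1.
- For: the tertiary carbinol C8 is made by an intramolecular 1,2-shift with relief of ring strain and under basic conditions. On this point the alternative is stronger than the chosen route, whose C8–O bond depends on intermolecular capture of a cation.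
- Against: A1 has a ketone at C9 where the target has a CH bearing CH2OAr. A one-carbon homologation at a carbonyl flanked by quaternary C10 and fully substituted C8, the setting of C9, and an ether formation at neopentylic C11 with 2 would all follow.
- Against: A2 already contains ring A and four stereocentres (C3, C4, C5, C10) and needs its own enantioselective synthesis. The key step adds one C–C bond and one stereocentre.
- Against: the shift is reversible, and the C8 configuration depends on how the C–O and C=O bonds are aligned in the migrating alkoxide.
- Comparison: the chosen cascade gives up certainty at C8 but builds both rings, C11 with its aryl ether and five stereocentres in one step.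

**Alternative 2:** the C5–C10 bond is cut across the decalin, giving the ten-membered (E)-enone A4 with an exocyclic methylene at C10. In the forward step Fe(acac)3 and PhSiH3 deliver a hydrogen atom to the methylene, and the tertiary C10 radical adds across the ring to C5 of the enone, giving the trans-decalin-7-one A3.
- For: the conditions are neutral, quaternary C10 and the ring fusion form in one step, and the radical ends in a single way (reduction to the enolate). On how the cascade terminates this is more predictable than a cation that can also lose a proton.
- Against: A3 has hydrogen where the target has the C8 hydroxyl, and a ketone at C7 that the target lacks. Regio- and face-selective α-hydroxylation at C8, removal of the C7 carbonyl next to the new carbinol, debenzylation, ether formation at C11 with 2, two desilylations and the selective acylation would follow.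
- Against: A4 is a medium ring with four stereocentres, made by the least favourable kind of ring closure, and the cis or trans outcome of the transannular step depends on its conformation.
- Comparison: the chosen route installs O8 in the ring-forming step and starts from an acyclic chain made in four steps.

**Alternative 3:** the arene is cut at C6–C7, C8–C8a and C4a–C8a (coumarin locants), giving the ethynyl ether A6 of the complete decalin and the dienyl diazoketone A7. In the forward step light induces a Wolff rearrangement of A7 to a vinylketene. This adds [2+2] to A6, the cyclobutenone opens (4π) and recloses (6π), and tautomerisation gives the 4-alkoxy-2-hydroxy-(E)-cinnamate A5.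
- For: the aryl ether is never made by substitution at neopentylic C11, the Lewis-basic coumarin sees no acid, and the polarity of the ynol ether fixes the regiochemistry. If the decalin had to be made first, these points would be as strong as or stronger than the chosen plan.
- Against: the step makes no stereocentre and no bond of the decalin. A6 already holds all six stereocentres, so the main problem is untouched, and the arene it builds is available ready-made as 2.
- Against: an ynol ether must be formed on a hindered alcohol under strongly basic conditions, A7 is itself light-sensitive, and A5 still needs E-to-Z isomerisation, lactonisation, two deprotections and the selective acylation.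
- Comparison: the chosen route forms the same ether in step 1 on an unhindered allylic carbon. The advantage of the alternative disappears, and what remains is the exposure of the coumarin to SnCl4, which is met with an extra equivalent of Lewis acid and low temperature.

Key step: step 5

Assumption (remark on the chemistry): the target has 3R, which maps onto the (10R,11R)-epoxide of the chain, so the Sharpless step needs D-(−)-diethyl tartrate. The water that ends the cascade is supplied deliberately as the aqua complex of SnCl4, since a dry Lewis acid would leave the C8 cation no oxygen nucleophile.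

## Route

Step 1
Reactants: 1 (2E,6E)-farnesol; 2 umbelliferone (7-hydroxy-2H-chromen-2-one)
Product: 3 umbelliprenin, 7-{[(2E,6E)-3,7,11-trimethyldodeca-2,6,10-trien-1-yl]oxy}-2H-chromen-2-one
Conditions: PPh3, DIAD, THF, 0 °C → rt
Reagents that add atoms: none
Why: Mitsunobu etherification: the acidic phenol 2 displaces the oxyphosphonium of the primary allylic alcohol by SN2 at C1, so both alkene geometries are kept and no stereocentre is involved.

Step 2
Reactants: 3 umbelliprenin
Product: 4 7-{[(2E,6E,10E)-12-hydroxy-3,7,11-trimethyldodeca-2,6,10-trien-1-yl]oxy}-2H-chromen-2-one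
Conditions: SeO2 (0.3 equiv), tBuOOH (3 equiv), salicylic acid (0.1 equiv), CH2Cl2, 0 °C → rt, stopped at partial conversion, 3 recovered
Reagents that add atoms: tert-butyl hydroperoxide, CC(C)(C)OO (net source of the new oxygen, passed on through SeO2, O=[Se]=O)
Why: Riley allylic oxidation in its catalytic form: SeO2 adds by an ene reaction to the terminal, most electron-rich and least hindered alkene, and the [2,3]-sigmatropic shift of the allylseleninic acid places oxygen on the E-methyl, so the E-allylic alcohol follows from the mechanism. The coumarin and the aryl ether are not oxidised under these conditions.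

Step 3
Reactants: 4 12-hydroxyumbelliprenin
Product: 5 7-{[(2E,6E)-9-[(2R,3R)-3-(hydroxymethyl)-3-methyloxiran-2-yl]-3,7-dimethylnona-2,6-dien-1-yl]oxy}-2H-chromen-2-one (10R,11R in chain locants)
Conditions: Ti(OiPr)4 (0.1 equiv), D-(−)-diethyl tartrate (0.12 equiv), tBuOOH (2 equiv), 4 Å MS, CH2Cl2, −20 °C
Reagents that add atoms: tert-butyl hydroperoxide, CC(C)(C)OO
Why: Sharpless asymmetric epoxidation: the allylic alkoxide binds to the Ti(OiPr)4/tartrate complex, which delivers the peroxide oxygen to one alkene face. With the D-(−)-tartrate an (E)-2-methylalk-2-en-1-ol gives the (R,R)-oxirane, and the trans relation of chain and CH2OH comes from the E alkene. The two internal alkenes have no directing hydroxyl and stay.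

Step 4
Reactants: 5 (10R,11R)-epoxy alcohol
Product: 6 7-{[(2E,6E)-9-[(2R,3R)-3-{[tert-butyl(diphenyl)silyl]oxymethyl}-3-methyloxiran-2-yl]-3,7-dimethylnona-2,6-dien-1-yl]oxy}-2H-chromen-2-one
Conditions: TBDPSCl, imidazole, CH2Cl2, 0 °C → rt
Reagents that add atoms: tert-butyl(chloro)diphenylsilane, CC(C)(C)[Si](Cl)(c1ccccc1)c1ccccc1
Why: Silylation of a primary alcohol under imidazole catalysis; the mild base leaves the epoxide and its two stereocentres untouched, and the bulky silyl ether neither chelates a Lewis acid nor participates at the epoxide carbon in step 5.

Step 5
Reactants: 6 epoxy silyl ether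
Product: 7 7-{[(1R,2S,4aS,5S,6R,8aR)-5-{[tert-butyl(diphenyl)silyl]oxymethyl}-2,6-dihydroxy-2,5,8a-trimethyldecahydronaphthalen-1-yl]methoxy}-2H-chromen-2-one (3R,4S,5S,8S,9R,10R in decalin locants)
Conditions: SnCl4 (2.5 equiv) premixed with H2O (2.5 equiv), CH2Cl2–EtNO2 (4:1), 0.01 M, −78 → −40 °C; sat. aq NaHCO3
Reagents that add atoms: water, O
Why: The SnCl4 aqua complex acts as a Lewis-acid-assisted Brønsted acid on the epoxide oxygen; the C4–O bond gives way at the tertiary carbon while C5 of the central alkene attacks anti (C4–C5), the C10 cation is taken by C9 of the allylic-ether alkene (C9–C10), and the tertiary C8 cation is captured by tin-bound water (C8–O), so the net change is addition of one H2O. The closest known reaction type is the Lewis-acid-promoted epoxy-polyene cyclisation with hydroxyl termination. Ring A closes 6-endo (both epoxide carbons and both alkene carbons end up in the ring) through a chair, and ring B closes 6-endo-trig through a second chair. C3 keeps the epoxide configuration because its C–O bond is never broken, and C4 is set by inversion at the epoxide carbon, which turns the E-CH2OSi group equatorial and the methyl axial. C5 and C10 come from anti addition across the 6E alkene in the chair, which gives the trans fusion with the C10 methyl syn to O3, and C9 comes from the E geometry of the 2,3-alkene, which leaves CH2OAr equatorial. C8 is set by attack anti to the new C9–C10 bond, from the equatorial side, the axial side being blocked by the 1,3-diaxial C10 methyl. The step needs opening at the tertiary epoxide carbon, completion of ring B and hydration in place of proton loss: the first is secured by the substitution of the epoxide and the non-chelating silyl ether, the second by the Markovnikov polarity of the 2,3-alkene, and the third only by the water carried on the Lewis acid, which is the weak point. One further equivalent of SnCl4 is allowed for the coumarin carbonyl, and the low temperature keeps the allylic aryl ether from ionising before the cascade has consumed that alkene.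

Step 6
Reactants: 7 bicyclic diol silyl ether
Product: 8 7-{[(1R,2S,4aS,5S,6R,8aR)-2,6-dihydroxy-5-(hydroxymethyl)-2,5,8a-trimethyldecahydronaphthalen-1-yl]methoxy}-2H-chromen-2-one
Conditions: TBAF, AcOH, THF, rt → 40 °C
Reagents that add atoms: none
Why: Fluoride-induced cleavage of the Si–O bond; buffering with acetic acid keeps the medium from opening the lactone or dehydrating the tertiary carbinol, and no stereocentre is touched.

Step 7
Reactants: 8 triol; 9 angelic acid, (2Z)-2-methylbut-2-enoic acid
Product: 11 target CNP0139045.1 (the 15-O-angelate of 8), via angeloyl 2,4,6-trichlorobenzoyl anhydride 10 (not isolated)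
Conditions: 2,4,6-trichlorobenzoyl chloride, Et3N, toluene, rt; then 8, toluene, 70 °C, no nucleophilic catalyst
Reagents that add atoms: 2,4,6-trichlorobenzoyl chloride, O=C(Cl)c1c(Cl)cc(Cl)cc1Cl (its acyl group is found in 10 only and is lost again on the way to 11)
Why: Yamaguchi-type esterification through the mixed anhydride: the alcohol attacks the angeloyl carbonyl because the aroyl carbonyl is shielded by its two ortho chlorines, and the primary O15 reacts ahead of the secondary O3 (flanked by quaternary C4) and the tertiary O8. Leaving out a nucleophilic catalyst avoids the addition–elimination that would turn the Z alkene into the E isomer.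

## Compound list

1 | (2E,6E)-farnesol, (2E,6E)-3,7,11-trimethyldodeca-2,6,10-trien-1-ol | CC(C)=CCC/C(C)=C/CC/C(C)=C/CO | starting material
2 | umbelliferone, 7-hydroxy-2H-chromen-2-one | O=c1ccc2ccc(O)cc2o1 | starting material
3 | umbelliprenin, 7-{[(2E,6E)-3,7,11-trimethyldodeca-2,6,10-trien-1-yl]oxy}-2H-chromen-2-one | O=c1ccc2ccc(OC/C=C(\C)CC/C=C(\C)CCC=C(C)C)cc2o1 | intermediate
4 | 7-{[(2E,6E,10E)-12-hydroxy-3,7,11-trimethyldodeca-2,6,10-trien-1-yl]oxy}-2H-chromen-2-one | O=c1ccc2ccc(OC/C=C(\C)CC/C=C(\C)CC/C=C(\C)CO)cc2o1 | intermediate
5 | 7-{[(2E,6E)-9-[(2R,3R)-3-(hydroxymethyl)-3-methyloxiran-2-yl]-3,7-dimethylnona-2,6-dien-1-yl]oxy}-2H-chromen-2-one | O=c1ccc2ccc(OC/C=C(\C)CC/C=C(\C)CC[C@H]3O[C@]3(C)CO)cc2o1 | intermediate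
6 | 7-{[(2E,6E)-9-[(2R,3R)-3-{[tert-butyl(diphenyl)silyl]oxymethyl}-3-methyloxiran-2-yl]-3,7-dimethylnona-2,6-dien-1-yl]oxy}-2H-chromen-2-one | O=c1ccc2ccc(OC/C=C(\C)CC/C=C(\C)CC[C@H]3O[C@]3(C)CO[Si](c4ccccc4)(c4ccccc4)C(C)(C)C)cc2o1 | intermediate
7 | 7-{[(1R,2S,4aS,5S,6R,8aR)-5-{[tert-butyl(diphenyl)silyl]oxymethyl}-2,6-dihydroxy-2,5,8a-trimethyldecahydronaphthalen-1-yl]methoxy}-2H-chromen-2-one | CC(C)(C)[Si](c1ccccc1)(c1ccccc1)OC[C@]1(C)[C@H]2CC[C@](C)(O)[C@@H](COc3ccc4ccc(=O)oc4c3)[C@]2(C)CC[C@H]1O | intermediate
8 | 7-{[(1R,2S,4aS,5S,6R,8aR)-2,6-dihydroxy-5-(hydroxymethyl)-2,5,8a-trimethyldecahydronaphthalen-1-yl]methoxy}-2H-chromen-2-one | OC[C@]1(C)[C@H]2CC[C@](C)(O)[C@@H](COc3ccc4ccc(=O)oc4c3)[C@]2(C)CC[C@H]1O | intermediate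
9 | angelic acid, (2Z)-2-methylbut-2-enoic acid | C/C=C(/C)C(=O)O | starting material
10 | (2Z)-2-methylbut-2-enoic 2,4,6-trichlorobenzoic anhydride | C/C=C(/C)C(=O)OC(=O)c1c(Cl)cc(Cl)cc1Cl | intermediate (not isolated)
11 | CNP0139045.1, 7-{[(1R,2S,4aS,5S,6R,8aR)-2,6-dihydroxy-2,5,8a-trimethyl-5-{[(2Z)-2-methylbut-2-enoyl]oxymethyl}decahydronaphthalen-1-yl]methoxy}-2H-chromen-2-one | C/C=C(/C)C(=O)OC[C@]1(C)[C@H]2CC[C@](C)(O)[C@@H](COc3ccc4ccc(=O)oc4c3)[C@]2(C)CC[C@H]1O | target

## Step count and least certain steps

Total: 7 steps. Longest linear sequence: 7 steps (1 → 3 → 4 → 5 → 6 → 7 → 8 → 11); 2 and 9 enter as commercial partners in steps 1 and 7.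

**Step 5 (key step).** The most likely failure is that the C8 cation loses a proton instead of taking up water, because proton loss is intramolecular and fast while water is present only in small amount. Other possible failures:
- the cascade stops after ring A, since the aryloxy group makes the 2,3-alkene the poorer nucleophile;
- the allylic C–O bond ionises before the cascade reaches that alkene;
- a hydride shifts in the opened epoxide.

Fallback, setting out from 6: the cyclisation is run dry with MeAlCl2 in CH2Cl2 at −78 °C, so that proton loss is the intended ending. This should give the exocyclic C8-methylene bicycle F1 and its C7–C8 alkene isomer F2. The mixture is then hydrated by hydrogen-atom transfer (Co(acac)2, PhSiH3, O2, THF/iPrOH, rt). Both isomers give the same tertiary C8 radical, oxygen is expected to enter from the equatorial side away from the axial C10 methyl, and reduction of the peroxide returns the route at 7. Alkenes formed beside 7 in step 5 itself can be sent through the same hydration. The coumarin C3–C4 alkene is the group to watch there.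

**Step 7.** Acylation may lose site selectivity between O15 and O3 at the temperature a neopentyl hydroxyl needs, and the Z alkene may isomerise by reversible addition of nucleophiles. Fallback, setting out from 7:
- O3 is esterified with levulinic acid (DCC, cat. DMAP, CH2Cl2) to the 3-O-levulinate silyl ether F3;
- the silyl group is removed with HF·pyridine in THF to the 3-O-levulinate 8,15-diol F4;
- F4 is acylated with excess 10 in toluene to the 15-O-angelate 3-O-levulinate F5, now without a competing secondary hydroxyl;
- the levulinate is taken off with hydrazine acetate in CH2Cl2/MeOH at rt, which returns the route at 11.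

**Step 2.** Over-oxidation to the enal, oxidation at internal allylic positions and low conversion are the usual limits of this oxidation on a triene. Fallback, setting out from 3: cross-metathesis with methacrolein (second-generation Hoveyda–Grubbs catalyst, CH2Cl2, 40 °C) exchanges only the terminal isopropylidene group and should give the (E)-12-oxo compound F6. Luche reduction (NaBH4, CeCl3·7H2O, MeOH, 0 °C) reduces the aldehyde without touching the lactone and returns the route at 4.

**Step 1.** Allylic transposition (SN2′), alkylation of the reduced azodicarboxylate and a difficult separation from the phosphine oxide may cut the throughput. Fallback, setting out from 1: PBr3 in Et2O at 0 °C gives (2E,6E)-farnesyl bromide F7, which alkylates 2 with K2CO3 in acetone at rt and returns the route at 3.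

## Further compounds

F1 | step 5 | 8(12)-ene: 7-{[5-(TBDPS-oxymethyl)-6-hydroxy-5,8a-dimethyl-2-methylidenedecahydronaphthalen-1-yl]methoxy}-2H-chromen-2-one, configuration as in 7 | CC(C)(C)[Si](c1ccccc1)(c1ccccc1)OC[C@]1(C)[C@H]2CCC(=C)[C@@H](COc3ccc4ccc(=O)oc4c3)[C@]2(C)CC[C@H]1O
F2 | step 5 | 7-ene: C7–C8 alkene isomer of F1 (8-methyl, 3-hydroxy, 15-O-TBDPS), configuration as in 7 | CC(C)(C)[Si](c1ccccc1)(c1ccccc1)OC[C@]1(C)[C@H]2CC=C(C)[C@@H](COc3ccc4ccc(=O)oc4c3)[C@]2(C)CC[C@H]1O
F3 | step 7 | 3-O-levulinate of 7 (15-O-TBDPS, 8-hydroxyl free) | CC(C)(C)[Si](c1ccccc1)(c1ccccc1)OC[C@]1(C)[C@H]2CC[C@](C)(O)[C@@H](COc3ccc4ccc(=O)oc4c3)[C@]2(C)CC[C@H]1OC(=O)CCC(C)=O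
F4 | step 7 | 3-O-levulinate of 8 (8,15-diol) | OC[C@]1(C)[C@H]2CC[C@](C)(O)[C@@H](COc3ccc4ccc(=O)oc4c3)[C@]2(C)CC[C@H]1OC(=O)CCC(C)=O
F5 | step 7 | 3-O-levulinate of 11 (15-O-angelate) | C/C=C(/C)C(=O)OC[C@]1(C)[C@H]2CC[C@](C)(O)[C@@H](COc3ccc4ccc(=O)oc4c3)[C@]2(C)CC[C@H]1OC(=O)CCC(C)=O
F6 | step 2 | (2E,6E,10E)-2,6,10-trimethyl-12-[(2-oxo-2H-chromen-7-yl)oxy]dodeca-2,6,10-trienal | O=c1ccc2ccc(OC/C=C(\C)CC/C=C(\C)CC/C=C(\C)C=O)cc2o1
F7 | step 1 | (2E,6E)-farnesyl bromide | CC(C)=CCC/C(C)=C/CC/C(C)=C/CBr
A1 | alternative 1 | 8-hydroxy-8-methyl decalin-9-one 3,15-acetonide (product of the α-ketol ring expansion) | CC1(C)OC[C@]2(C)[C@H]3CC[C@](C)(O)C(=O)[C@]3(C)CC[C@H]2O1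
A2 | alternative 1 | ring-contracted 9-acetyl-9-hydroxy hydrindane 3,15-acetonide (acetyl anti to the angular methyl) | CC1(C)OC[C@]2(C)[C@H]3CC[C@](O)(C(C)=O)[C@]3(C)CC[C@H]2O1
A3 | alternative 2 | trans-decalin-7-one with C8 methyl, C11 benzyl ether and 3,15-bis-TBS ethers | CC(C)(C)[Si](C)(C)OC[C@]1(C)[C@H]2CC(=O)[C@H](C)[C@@H](COCc3ccccc3)[C@]2(C)CC[C@H]1O[Si](C)(C)C(C)(C)C
A4 | alternative 2 | ten-membered (E)-enone with exocyclic methylene at C10 (C5=C6–C7=O, 3,15-bis-TBS, C11 benzyl ether) | CC(C)(C)[Si](C)(C)OC[C@]1(C)/C=C/C(=O)[C@H](C)[C@@H](COCc2ccccc2)C(=C)CC[C@H]1O[Si](C)(C)C(C)(C)C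
A5 | alternative 3 | methyl (E)-3-(2-hydroxy-4-alkoxyphenyl)acrylate on the decalin core (8-O-TES, 3,15-acetonide) | CC1(C)OC[C@]2(C)[C@H]3CC[C@](C)(O[Si](CC)(CC)CC)[C@@H](COc4cc(O)c(/C=C/C(=O)OC)cc4)[C@]3(C)CC[C@H]2O1
A6 | alternative 3 | C11 ethynyl ether of the decalin core (8-O-TES, 3,15-acetonide) | CC1(C)OC[C@]2(C)[C@H]3CC[C@](C)(O[Si](CC)(CC)CC)[C@@H](COC#C)[C@]3(C)CC[C@H]2O1
A7 | alternative 3 | methyl (2E,4E)-7-diazo-6-oxohepta-2,4-dienoate | COC(=O)/C=C/C=C/C(=O)C=[N+]=[N-]
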